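**Retrosynthetic overview**
1. Target 24 ⇐ 12-membered β-keto ester 21: two-carbon ring expansion by insertion of ethoxyethyne into the C8–C11 bond, then enol ether hydrolysis (the 14-membered ring is formed last).
2. 21 ⇐ acyclic β-keto ester 19 by intramolecular C-alkylation (C7–C8); 19 ⇐ epoxy aldehyde 17 + methyl diazoacetate.
3. 17 ⇐ Z-allylic alcohol 15 (Sharpless epoxidation, oxidation); the butyrolactone of 15 ⇐ palladium cyclocarbonylation of homopropargylic alcohol 14 (alkyne 11 + (R)-epichlorohydrin).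
4. 11 ⇐ Negishi coupling of alkyl iodide 6 with (Z)-iodide 9; 6 ⇐ lactone 3 from a rhodium-catalysed asymmetric 1,4-addition to furan-2(5H)-one.
5. Ring order: butyrolactone, then epoxide, then 12-membered carbocycle, then its expansion to the 14-membered ring.

Atom labels used below: macrocycle carbons C1 (CH bearing isopropenyl), C2, C3=C4, C5, C6 (CH–O of the lactone), C7, C8 (CH–CO2Me), C9 (C=O), C10, C11 (C=O), C12 (C–CH3, epoxide), C13 (epoxide CH), C14; C18 is the lactone carbonyl.

Assumption: C8 is a β-keto ester α-carbon that epimerises freely, so its (S) configuration is taken to be the thermodynamically preferred one and is set by equilibration in the last step; methyl diazoacetate and ethoxyethyne are bought as solutions.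

**Route**

Step 1
Reactants: 1 furan-2(5H)-one; 2 potassium trifluoro(prop-1-en-2-yl)borate
Product: 3 (4S)-4-(prop-1-en-2-yl)oxolan-2-one
Conditions: [Rh(cod)2]BF4 (3 mol %), (S)-BINAP (3.3 mol %), toluene/H2O (10:1), 100 °C
Reagents that add atoms: none
Why: Rhodium-catalysed asymmetric 1,4-addition (Hayashi–Miyaura type) of the alkenyl trifluoroborate to the butenolide, where (S)-BINAP is expected to give the (S) lactone by the same facial sense as with cyclic enones, which sets C1.

Step 2
Reactants: 3 (4S)-4-(prop-1-en-2-yl)oxolan-2-one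
Product: 5 (2S)-2-(prop-1-en-2-yl)pent-4-yn-1-ol, via lactol 4 (not isolated)
Conditions: DIBAL-H (1.1 equiv), CH2Cl2, −78 °C; then MeOH, K2CO3, dimethyl (1-diazo-2-oxopropyl)phosphonate, −78 °C → rt
Reagents that add atoms: dimethyl (1-diazo-2-oxopropyl)phosphonate, COP(=O)(OC)C(=[N+]=[N-])C(C)=O
Why: Half-reduction of the lactone and one-pot Seyferth–Gilbert homologation (Ohira–Bestmann reagent) of the open hydroxy aldehyde gives the terminal alkyne and frees the C14 alcohol, while C1 is β to the aldehyde and is not epimerised.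

Step 3
Reactants: 5 (2S)-2-(prop-1-en-2-yl)pent-4-yn-1-ol
Product: 6 (4S)-4-(iodomethyl)-5-methylhex-5-en-1-yne
Conditions: I2, PPh3, imidazole, CH2Cl2, 0 °C
Reagents that add atoms: iodine, II
Why: Appel iodination of the primary alcohol (SN2 at CH2), which does not touch the stereocenter, the alkyne or the alkene.

Step 4
Reactants: 7 prop-2-yn-1-ol
Product: 9 (2Z)-3-iodo-2-methylprop-2-en-1-ol, via vinylmagnesium alkoxide 8 (not isolated)
Conditions: MeMgBr (2.5 equiv), CuI (10 mol %), THF, −10 °C → rt; then I2, −78 → 0 °C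
Reagents that add atoms: methylmagnesium bromide, C[Mg]Br; iodine, II
Why: Copper-catalysed anti-carbomagnesiation of the propargylic alkoxide places methyl on C2 and magnesium on C3 cis to the CH2O group through a five-membered chelate, and iodinolysis with retention fixes the Z geometry that later becomes the cis epoxide.

Step 5
Reactants: 6 (4S)-4-(iodomethyl)-5-methylhex-5-en-1-yne; 9 (2Z)-3-iodo-2-methylprop-2-en-1-ol
Product: 11 (2Z,5S)-2-methyl-5-(prop-1-en-2-yl)oct-2-en-7-yn-1-ol, via alkylzinc iodide 10 (not isolated)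
Conditions: 6, Zn dust, LiCl, THF, 40 °C; then 9 (1.3 equiv), Pd(OAc)2 (2 mol %), SPhos (4 mol %), THF, 25 °C, slow addition of 10
Reagents that add atoms: none
Why: Negishi cross-coupling of the primary alkylzinc with the alkenyl iodide forms C13–C14 with retention of the Z geometry, and the palladium/SPhos system tolerates the free hydroxyl.

Step 6
Reactants: 11 (2Z,5S)-2-methyl-5-(prop-1-en-2-yl)oct-2-en-7-yn-1-ol; 12 (2R)-2-(chloromethyl)oxirane
Product: 14 (2Z,5S,10R)-11-chloro-2-methyl-5-(prop-1-en-2-yl)undec-2-en-7-yne-1,10-diol, via dilithio alkynide 13 (not isolated)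
Conditions: n-BuLi (2.1 equiv), THF, −78 °C; BF3·OEt2 (2.2 equiv); then 12 (1.3 equiv), −78 °C; H2O
Reagents that add atoms: none
Why: BF3-promoted opening of the epoxide at its CH2 terminus by the lithium acetylide (Yamaguchi-type alkynylation) forms C4–C5 without touching the C–O stereocenter, so (R)-epichlorohydrin delivers C6 in the required configuration.

Step 7
Reactants: 14 (2Z,5S,10R)-11-chloro-2-methyl-5-(prop-1-en-2-yl)undec-2-en-7-yne-1,10-diol
Product: 15 (3E,5R)-5-(chloromethyl)-3-[(3S,5Z)-7-hydroxy-6-methyl-3-(prop-1-en-2-yl)hept-5-en-1-ylidene]oxolan-2-one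
Conditions: PdI2 (5 mol %), PBu3 (10 mol %), CO (8 atm), MeCN, 75 °C
Reagents that add atoms: carbon monoxide, [C-]#[O+]
Why: Palladium-catalysed cyclocarbonylation of the homopropargylic alcohol, in which the alkoxycarbonylpalladium adds syn across the alkyne in a five-membered exo closure and protonolysis leaves H cis to the carbonyl, gives the (E)-alkylidene lactone, while the remote allylic alcohol and the chloride stay out.

Step 8
Reactants: 15 (3E,5R)-5-(chloromethyl)-3-[(3S,5Z)-7-hydroxy-6-methyl-3-(prop-1-en-2-yl)hept-5-en-1-ylidene]oxolan-2-one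
Product: 16 (3E,5R)-5-(chloromethyl)-3-{(3R)-4-[(2S,3R)-3-(hydroxymethyl)-3-methyloxiran-2-yl]-3-(prop-1-en-2-yl)butylidene}oxolan-2-one
Conditions: Ti(OiPr)4 (10 mol %), D-(−)-diisopropyl tartrate (12 mol %), t-BuOOH (2 equiv), 4 Å MS, CH2Cl2, −20 °C
Reagents that add atoms: tert-butyl hydroperoxide, CC(C)(C)OO
Why: Sharpless asymmetric epoxidation acts only on the allylic alcohol, is stereospecifically cis, and with the D-(−)-tartrate catalyst gives the (2R,3S) epoxy alcohol by reagent control, which is the 12S,13S epoxide of the target once C11 is oxidised.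

Step 9
Reactants: 16 (3E,5R)-5-(chloromethyl)-3-{(3R)-4-[(2S,3R)-3-(hydroxymethyl)-3-methyloxiran-2-yl]-3-(prop-1-en-2-yl)butylidene}oxolan-2-one
Product: 17 (2S,3S)-3-{(2R,4E)-4-[(5R)-5-(chloromethyl)-2-oxooxolan-3-ylidene]-2-(prop-1-en-2-yl)butyl}-2-methyloxirane-2-carbaldehyde
Conditions: Dess–Martin periodinane, NaHCO3, CH2Cl2, 0 °C → rt
Reagents that add atoms: none
Why: Buffered Dess–Martin oxidation of the primary epoxy alcohol gives an aldehyde with no α-hydrogen, so the epoxide centers cannot epimerise.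

Step 10
Reactants: 17 (2S,3S)-3-{(2R,4E)-4-[(5R)-5-(chloromethyl)-2-oxooxolan-3-ylidene]-2-(prop-1-en-2-yl)butyl}-2-methyloxirane-2-carbaldehyde; 18 methyl diazoacetate
Product: 19 methyl 3-[(2S,3S)-3-{(2R,4E)-4-[(5R)-5-(chloromethyl)-2-oxooxolan-3-ylidene]-2-(prop-1-en-2-yl)butyl}-2-methyloxiran-2-yl]-3-oxopropanoate
Conditions: SnCl2 (10 mol %), CH2Cl2, 0 °C → rt
Reagents that add atoms: none
Why: Roskamp homologation, in which the diazo ester adds to the SnCl2-activated aldehyde and a 1,2-hydride shift with loss of N2 gives the β-keto ester (C11 ketone, C8 methylene), while the quaternary epoxide carbon does not migrate.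

Step 11
Reactants: 19 methyl 3-[(2S,3S)-3-{(2R,4E)-4-[(5R)-5-(chloromethyl)-2-oxooxolan-3-ylidene]-2-(prop-1-en-2-yl)butyl}-2-methyloxiran-2-yl]-3-oxopropanoate
Product: 21 12-membered cyclic β-keto ester (24 lacking C9 and C10 with C8 bonded to the C11 ketone; C8 epimers), via iodide 20 (not isolated)
Conditions: NaI (3 equiv), Cs2CO3 (2 equiv), MeCN, 60 °C, syringe-pump addition to 2 mM
Reagents that add atoms: none
Why: Intramolecular C-alkylation of the caesium β-keto ester enolate at C8 by the primary iodide formed in situ by Finkelstein exchange closes the 12-membered ring under high dilution, helped by the rigid alkylidene lactone and cis-epoxide, and leaves C8 as an equilibrating epimer mixture.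

Step 12
Reactants: 21 12-membered cyclic β-keto ester; 22 ethoxyethyne
Product: 24 target CNP0108136.1, via enol ether 23 (not isolated)
Conditions: [ReBr(CO)3(thf)]2 (5 mol %), BnNC (10 mol %), 22 (3 equiv), toluene, 60 °C, sealed tube; then 1 M aq. HCl, THF, 0 °C → rt
Reagents that add atoms: water, O
Why: Proposed new method: the rhenium enolate of the β-keto ester should add through C8 to the oxygen-bearing carbon of the ynol ether (a ketene surrogate), the resulting alkenylrhenium should close onto the C11 ketone to a cyclobutenolate whose retro-aldol opening cleaves C8–C11 and leaves C9–C10 inserted (12- to 14-membered ring, no pericyclic step), and aqueous acid then turns the C9 enol ether into the ketone while the acidic C8–H equilibrates to the (8S) epimer assumed most stable; the closest known reaction is the rhenium-catalysed insertion of terminal alkynes into the C–C bond of cyclic β-keto esters (two-carbon ring expansion).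

**Compound list**

1 | furan-2(5H)-one | O=C1C=CCO1 | starting material
2 | potassium trifluoro(prop-1-en-2-yl)borate | [K+].F[B-](F)(F)C(C)=C | starting material
3 | (4S)-4-(prop-1-en-2-yl)oxolan-2-one | C=C(C)[C@@H]1CC(=O)OC1 | intermediate
4 | (4S)-4-(prop-1-en-2-yl)oxolan-2-ol (lactol, anomer mixture) | C=C(C)[C@@H]1CC(O)OC1 | intermediate
5 | (2S)-2-(prop-1-en-2-yl)pent-4-yn-1-ol | C=C(C)[C@@H](CO)CC#C | intermediate
6 | (4S)-4-(iodomethyl)-5-methylhex-5-en-1-yne | C=C(C)[C@@H](CI)CC#C | intermediate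
7 | prop-2-yn-1-ol | OCC#C | starting material
8 | bromomagnesium (2Z)-3-(bromomagnesio)-2-methylprop-2-en-1-olate | Br[Mg]OC/C(C)=C\[Mg]Br | intermediate
9 | (2Z)-3-iodo-2-methylprop-2-en-1-ol | OC/C(C)=C\I | intermediate
10 | iodo[(2S)-2-(prop-1-en-2-yl)pent-4-yn-1-yl]zinc | C=C(C)[C@@H](C[Zn]I)CC#C | intermediate
11 | (2Z,5S)-2-methyl-5-(prop-1-en-2-yl)oct-2-en-7-yn-1-ol | C=C(C)[C@@H](C/C=C(C)\CO)CC#C | intermediate
12 | (2R)-2-(chloromethyl)oxirane, (R)-epichlorohydrin | ClC[C@H]1CO1 | starting material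
13 | lithium (2Z,5S)-8-lithio-2-methyl-5-(prop-1-en-2-yl)oct-2-en-7-yn-1-olate | C=C(C)[C@@H](C/C=C(C)\CO[Li])CC#C[Li] | intermediate
14 | (2Z,5S,10R)-11-chloro-2-methyl-5-(prop-1-en-2-yl)undec-2-en-7-yne-1,10-diol | C=C(C)[C@@H](C/C=C(C)\CO)CC#CC[C@@H](O)CCl | intermediate
15 | (3E,5R)-5-(chloromethyl)-3-[(3S,5Z)-7-hydroxy-6-methyl-3-(prop-1-en-2-yl)hept-5-en-1-ylidene]oxolan-2-one | C=C(C)[C@@H](C/C=C(C)\CO)C/C=C1\C[C@H](CCl)OC1=O | intermediate
16 | (3E,5R)-5-(chloromethyl)-3-{(3R)-4-[(2S,3R)-3-(hydroxymethyl)-3-methyloxiran-2-yl]-3-(prop-1-en-2-yl)butylidene}oxolan-2-one | C=C(C)[C@@H](C[C@@H]1O[C@]1(C)CO)C/C=C2\C[C@H](CCl)OC2=O | intermediate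
17 | (2S,3S)-3-{(2R,4E)-4-[(5R)-5-(chloromethyl)-2-oxooxolan-3-ylidene]-2-(prop-1-en-2-yl)butyl}-2-methyloxirane-2-carbaldehyde | C=C(C)[C@@H](C[C@@H]1O[C@]1(C)C=O)C/C=C2\C[C@H](CCl)OC2=O | intermediate
18 | methyl diazoacetate | COC(=O)C=[N+]=[N-] | starting material
19 | methyl 3-[(2S,3S)-3-{(2R,4E)-4-[(5R)-5-(chloromethyl)-2-oxooxolan-3-ylidene]-2-(prop-1-en-2-yl)butyl}-2-methyloxiran-2-yl]-3-oxopropanoate | C=C(C)[C@@H](C[C@@H]1O[C@]1(C)C(=O)CC(=O)OC)C/C=C2\C[C@H](CCl)OC2=O | intermediate
20 | methyl 3-[(2S,3S)-3-{(2R,4E)-4-[(5R)-5-(iodomethyl)-2-oxooxolan-3-ylidene]-2-(prop-1-en-2-yl)butyl}-2-methyloxiran-2-yl]-3-oxopropanoate | C=C(C)[C@@H](C[C@@H]1O[C@]1(C)C(=O)CC(=O)OC)C/C=C2\C[C@H](CI)OC2=O | intermediate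
21 | 12-membered cyclic β-keto ester: 24 lacking C9 and C10, C8 bonded to the C11 ketone; 1R,6S,12S,13S,3E; C8 epimer mixture | C=C(C)[C@@H]1C/C=C2\C[C@H](CC(C(=O)OC)C(=O)[C@@]3(C)O[C@H]3C1)OC2=O | intermediate
22 | ethoxyethyne | C#COCC | starting material
23 | C9 ethyl enol ether of 24 (C8=C9 double bond, geometry not assigned) | C=C(C)[C@@H]1C/C=C2\C[C@H](CC(C(=O)OC)=C(OCC)CC(=O)[C@@]3(C)O[C@H]3C1)OC2=O | intermediate
24 | CNP0108136.1: 14-membered (1R,6S,8S,12S,13S,3E) epoxy diketo methyl ester bridged by the α-alkylidene γ-butyrolactone | C=C(C)[C@@H]1C/C=C2\C[C@H](C[C@H](C(=O)OC)C(=O)CC(=O)[C@@]3(C)O[C@H]3C1)OC2=O | target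

**Step count and risks**

Total: 12 steps. Longest linear sequence: 11 steps (steps 1–3 and 5–12); step 4 is a one-step side branch.

Most likely to fail, first: step 12, the proposed ring expansion. The ynol ether may O-acylate the enol or oligomerise, and the Lewis-acidic rhenium or the acid hydrolysis may open the epoxy ketone. The fallback uses known chemistry, sets out from aldehyde 17 and comes back at 24. Methyl 3-oxobutanoate F12 is converted into its sodium lithium dianion F13 (NaH, then n-BuLi, THF, 0 → −78 °C) and added to 17 (Weiler dianion aldol), giving the δ-hydroxy β-keto ester F14. Intramolecular C-alkylation at C8 (NaI, Cs2CO3, MeCN, 60 °C, high dilution), which runs through the iodide F15, closes the 14-membered ring directly to the C11 carbinol F16. Dess–Martin oxidation of the β-hydroxy ketone to the 1,3-diketone then gives 24.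

Second: step 11, the 12-membered ring closure. The iodomethyl group next to the lactone oxygen is a slow SN2 partner, so O-alkylation to a 14-membered enol ether, elimination and oligomers can compete. The fallback changes the electrophile to an epoxide, sets out from 15 and comes back at 21. K2CO3 in MeOH opens the lactone and the freed C6 alkoxide closes on CH2Cl, giving the epoxy methyl ester F8. Sharpless epoxidation as in step 8 gives the epoxy alcohol F9, Dess–Martin oxidation gives the aldehyde F10 and Roskamp homologation gives the β-keto ester F11. With Cs2CO3 in DMF under high dilution the C8 enolate opens the terminal epoxide at C7, and the released C6 alkoxide re-forms the butyrolactone on the enoate methyl ester (the β-keto ester is protected as its enolate), giving 21.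

Third: step 7, the cyclocarbonylation. An internal alkyne in a polyfunctional substrate may react slowly or give E/Z and regio-isomers. The fallback builds the alkylidene lactone by aldol condensation, sets out from 3 and comes back at 15. Lactone 3 is reduced with DIBAL-H and lactol 4 is isolated. (5R)-5-(Chloromethyl)oxolan-2-one F1 is deprotonated with LDA (THF, −78 °C) to its lithium enolate F2, and addition of 4 gives the β-hydroxy lactone diol F3. MsCl and Et3N give the bis(methanesulfonate) F4, and DBU eliminates the β-sulfonate to the (E)-alkylidene lactone primary methanesulfonate F5. NaI in acetone gives the primary iodide F6, zinc insertion (Zn, LiCl, THF) gives the alkylzinc iodide F7, and Negishi coupling with 9 as in step 5 gives 15.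

**Further compounds**

F1 | step 7 | (5R)-5-(chloromethyl)oxolan-2-one | O=C1CC[C@H](CCl)O1
F2 | step 7 | lithium (5R)-5-(chloromethyl)-4,5-dihydrofuran-2-olate | [Li]OC1=CC[C@H](CCl)O1
F3 | step 7 | (5R)-5-(chloromethyl)-3-[(3S)-1-hydroxy-3-(hydroxymethyl)-4-methylpent-4-en-1-yl]oxolan-2-one (new carbinol and α centers unassigned) | C=C(C)[C@@H](CO)CC(O)C1C[C@H](CCl)OC1=O
F4 | step 7 | bis(methanesulfonate) of F3 | C=C(C)[C@@H](COS(C)(=O)=O)CC(OS(C)(=O)=O)C1C[C@H](CCl)OC1=O
F5 | step 7 | (2S,4E)-4-[(5R)-5-(chloromethyl)-2-oxooxolan-3-ylidene]-2-(prop-1-en-2-yl)butyl methanesulfonate | C=C(C)[C@@H](COS(C)(=O)=O)C/C=C1\C[C@H](CCl)OC1=O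
F6 | step 7 | (3E,5R)-5-(chloromethyl)-3-[(3S)-3-(iodomethyl)-4-methylpent-4-en-1-ylidene]oxolan-2-one | C=C(C)[C@@H](CI)C/C=C1\C[C@H](CCl)OC1=O
F7 | step 7 | {(2S,4E)-4-[(5R)-5-(chloromethyl)-2-oxooxolan-3-ylidene]-2-(prop-1-en-2-yl)butyl}(iodo)zinc | C=C(C)[C@@H](C[Zn]I)C/C=C1\C[C@H](CCl)OC1=O
F8 | step 11 | methyl (2E,5S,7Z)-9-hydroxy-8-methyl-2-{[(2R)-oxiran-2-yl]methyl}-5-(prop-1-en-2-yl)nona-2,7-dienoate | C=C(C)[C@@H](C/C=C(C)\CO)C/C=C(\C[C@@H]1CO1)C(=O)OC
F9 | step 11 | methyl (2E,5R)-6-[(2S,3R)-3-(hydroxymethyl)-3-methyloxiran-2-yl]-2-{[(2R)-oxiran-2-yl]methyl}-5-(prop-1-en-2-yl)hex-2-enoate | C=C(C)[C@@H](C[C@@H]1O[C@]1(C)CO)C/C=C(\C[C@@H]2CO2)C(=O)OC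
F10 | step 11 | methyl (2E,5R)-6-[(2S,3S)-3-formyl-3-methyloxiran-2-yl]-2-{[(2R)-oxiran-2-yl]methyl}-5-(prop-1-en-2-yl)hex-2-enoate | C=C(C)[C@@H](C[C@@H]1O[C@]1(C)C=O)C/C=C(\C[C@@H]2CO2)C(=O)OC
F11 | step 11 | methyl (2E,5R)-6-[(2S,3S)-3-(3-methoxy-3-oxopropanoyl)-3-methyloxiran-2-yl]-2-{[(2R)-oxiran-2-yl]methyl}-5-(prop-1-en-2-yl)hex-2-enoate | C=C(C)[C@@H](C[C@@H]1O[C@]1(C)C(=O)CC(=O)OC)C/C=C(\C[C@@H]2CO2)C(=O)OC
F12 | step 12 | methyl 3-oxobutanoate | CC(=O)CC(=O)OC
F13 | step 12 | sodium lithium dianion of methyl 3-oxobutanoate | C=C(O[Li])C=C(OC)O[Na]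
F14 | step 12 | methyl 5-[(2R,3S)-3-{(2R,4E)-4-[(5R)-5-(chloromethyl)-2-oxooxolan-3-ylidene]-2-(prop-1-en-2-yl)butyl}-2-methyloxiran-2-yl]-5-hydroxy-3-oxopentanoate (carbinol epimers) | C=C(C)[C@@H](C[C@@H]1O[C@]1(C)C(O)CC(=O)CC(=O)OC)C/C=C2\C[C@H](CCl)OC2=O
F15 | step 12 | iodide corresponding to F14 (CH2I in place of CH2Cl) | C=C(C)[C@@H](C[C@@H]1O[C@]1(C)C(O)CC(=O)CC(=O)OC)C/C=C2\C[C@H](CI)OC2=O
F16 | step 12 | C11 carbinol of 24 (11-hydroxy-9-oxo macrocycle; C8 and C11 epimers) | C=C(C)[C@@H]1C/C=C2\C[C@H](CC(C(=O)OC)C(=O)CC(O)[C@@]3(C)O[C@H]3C1)OC2=O
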